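At the reading, 10 min after the start, violet holds the intermediate that has been made and not yet lost. So we need how much is made and how long it has stood.

| flask | substrate | partner | temperature | remark | time |
|---|---|---|---|---|---|
| west | 5.5 mM | 8.8 mM | 65 °C | run made earlier |  |
| south | 22 mM | 8.8 mM | 95 °C | run made earlier |  |
| violet | 11 mM | 8.80 mM | 70 °C |  | 10 min |
| green | 11 mM | 8.80 mM | 120 °C |  | 10 min |
| teal | 11 mM | 8.80 mM | 95 °C |  | 10 min |

| run | time / min | intermediate / % | target / % |
|---|---|---|---|
| west | 1.00 | 21 | 2 |
| west | 3.00 | 42 | 3 |
| west | 5.00 | 51 | 9 |
| west | 8.00 | 48 | 18 |
| south | 0.200 | 21 | 4 |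
| south | 0.417 | 19 | 11 |
| south | 0.833 | 10 | 15 |
| south | 2.50 | 3 | 20 |

(standard deviation of a reading: 1.5 percentage points)

- the earlier runs were read with a standard deviation of 1.5 percentage points
- a reading or a percentage of target counts all its forms, free or not

1. the flask that comes out highest in amount of intermediate, in percent of the substrate charged, or "all alike" when all lie within 1.5 percentage points (violet / green / teal / all alike)
2. intermediate at the end, in percent of the substrate charged, violet
3. intermediate at the end, in percent of the substrate charged, green
4. intermediate at the end, in percent of the substrate charged, teal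

We take one partner per intermediate. Violet's limiting reagent is then partner, which caps intermediate at 80.0% of the substrate. West has partner in surplus.

The first readings give a making constant of 0.0297 mM⁻¹ min⁻¹ in west and 0.263 mM⁻¹ min⁻¹ in south. Violet lies 0.167 of the way between them in temperature, so on a log scale we get 0.0427 mM⁻¹ min⁻¹.

In the south readings, intermediate plus target falls from 30.0% at 0.417 min to 23.0% at 2.50 min. So something we do not read also takes intermediate. If south had reached its partner cap of 40.0% by the last reading, target held 0.541 of what was used there. West's target slope over its last two readings, per mean intermediate and divided by that share, gives 0.112 min⁻¹. South's last two readings give 0.722 min⁻¹. The same interpolation gives 0.153 min⁻¹ for violet. We call this the loss constant, the first-order rate at which intermediate disappears, summed over its exits.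

We lump the making at the mid-time, when half of the limiting charge is used. In violet that reckons to 1.94 min, so we reckon that a fraction 0.292 survives. The full cap gives a first answer of 23.3%. But our making constant puts [partner] at 1.00 mM at the end, so the second round gives 20.7%.

West's mid-time is 3.25 min, and its survival at the last reading is 0.587. By this reckoning violet keeps a smaller fraction at its reading than west at its last, from a lower cap.

For teal, the same reckoning with south's constants gives 0.0734%. Green is hotter, and we expect it lower still. So we expect violet highest.

The forecast says violet: 18% for violet (12% to 25%), 0.4% for green and 2% for teal, the two flasks where “the partner is gone quickly”; its violet lies below ours and its teal above.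

The flasks give violet as highest: violet 23.1%, green 0%, teal 0.0419%. Violet stands 2.4 percentage points above our reckoning.

    partner + target ⇌ idle adduct, settled at all times (K = 44.0 L mol⁻¹, ΔH = −22.0 kJ mol⁻¹)
    substrate + partner → intermediate + released group (k = 0.790 L mol⁻¹ s⁻¹, Ea = 69.0 kJ mol⁻¹)
    intermediate → decomposed reagent (k = 9.10 × 10⁻⁴ s⁻¹, Ea = 89.0 kJ mol⁻¹)
    intermediate → target (k = 0.00170 s⁻¹, Ea = 111 kJ mol⁻¹)
    target ⇌ isomer of the product (K = 0.720, k = 0.00100 s⁻¹, Ea = 109 kJ mol⁻¹, ΔH = −12.0 kJ mol⁻¹)
    (constants at 70 °C)

The neighbour is violet charged with 2.2 mM of partner, 0.200 equiv to substrate, at the same temperature. So 0.153 min⁻¹ carries over. Its mid-time is 1.56 min, and [partner] at the end reckons to 0.0412 mM. Survival reckons to 0.275, which gives 5.40% of the substrate charged. The neighbour holds 5.97%.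

The numbers in the tables stem from a simulated flask for an exercise; noise was put on by code.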